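- In ash the coupling partner (0.520 M) exceeds the substrate (0.40 M), and in oak (0.780 M) it exceeds it further, so you write your balance on the substrate, here the limiting reagent.

common to all: substrate 0.40 M
- violet: coupling partner 0.49 M; run made earlier
- teal: coupling partner 0.66 M; run made earlier
- red: coupling partner 0.93 M; run made earlier
- ash: coupling partner 0.520 M; time 40 h
- oak: coupling partner 0.780 M; time 40 h

| run | time / h | bis adduct / % | substrate / % | side product / % | first product / % |
|---|---|---|---|---|---|
| violet | 2.50 | 6.3 | 32.8 | 3.1 | 57.7 |
| violet | 8.00 | 4.0 | 10.6 | 7.9 | 77.2 |
| violet | 12.0 | 3.7 | 6.8 | 9.2 | 81.2 |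
| violet | 20.0 | 2.9 | 2.4 | 9.9 | 84.4 |
| violet | 30.0 | 2.4 | 0.8 | 12.7 | 85.5 |
| teal | 2.50 | 12.1 | 21.4 | 2.8 | 64.8 |
| teal | 8.00 | 9.6 | 2.3 | 5.3 | 81.8 |
| teal | 12.0 | 9.5 | 0.4 | 4.9 | 85.3 |
| teal | 20.0 | 8.5 | 0.2 | 5.0 | 86.4 |
| teal | 30.0 | 6.5 | 0.1 | 5.7 | 87.6 |
| red | 2.50 | 19.9 | 9.9 | 2.0 | 68.4 |
| red | 4.00 | 19.3 | 2.5 | 2.7 | 74.1 |
| red | 8.00 | 18.8 | 1.4 | 1.8 | 78.2 |
| red | 15.0 | 17.1 | 0 | 2.6 | 79.6 |
| red | 30.0 | 13.8 | 0.5 | 3.0 | 83.4 |

(scatter of a reading: 0.5 percentage points)

* which of these there is most of at the end, counted by the substrate in it, ash (side product / first product / substrate / bis adduct)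
* which of these there is most of at the end, counted by the substrate in it, oak (side product / first product / substrate / bis adduct)
* amount of the one of these that there is most of at the end, in percent of the substrate charged, ash
* amount of the one of these that there is most of at the end, in percent of the substrate charged, oak

- percent here means substrate units held: one side product counts as two
- the analysis behind the earlier runs scatters by 0.5 percentage points, standard deviation
- reactions considered so far: substrate + coupling partner -> first product; coupling partner + first product <-> bis adduct; coupling partner <-> dormant form; substrate + first product -> side product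

- Begin with the main step: substrate and coupling partner give first product, one for each substrate used, and so far the balance holds nothing else.
- Add the bis adduct, which takes first product away: at the last readings it stands at 2.4% in violet, 6.5% in teal and 13.8% in red, more with more partner.
- Add the side product, which goes the other way: 12.7%, 5.7% and 3.0% in the same runs, less with more partner.
- Teal's first product at 30.0 h, 87.6%, leaves 12.4%: call this the leak L, the share of the charged substrate held anywhere except in first product.
- Violet's L is 14.5% and red's is 16.6%, so L dips at teal among these runs, each reading carrying a scatter of 0.5 percentage points.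
- Add the dormant form last, the step that parks coupling partner: between 20.0 h and 30.0 h teal's bis adduct falls from 8.5% to 6.5%, and its first product gains 1.2 points.
- My own reckoning draws L on a straight line in partner, giving 14.1% for ash and 14.3% for oak, then adds teal's gain for the last 10.0 h: first product 87.1% in ash and 86.9% in oak.
- The forecast names first product for ash and first product for oak, at 86.5% and 87.5%, expecting that the bis adduct “slowly drains back to first product”; it puts oak above ash, whereas my two numbers stand 0.20 points apart, with a reading scattering by 0.5 points, so mine do not separate the two flasks.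

    substrate + coupling partner → first product (k = 1.50 M⁻¹ h⁻¹)
    coupling partner + first product ⇌ bis adduct (K = 0.627 M⁻¹, k = 0.687 M⁻¹ h⁻¹)
    coupling partner ⇌ dormant form (K = 1.60, k = 0.0269 h⁻¹)
    substrate + first product → side product (k = 0.0769 M⁻¹ h⁻¹)

- The flask gives first product on top in ash at 87.1% and first product on top in oak at 86.6%, so the forecast held, and L is 12.9% and 13.4%, both above teal's 12.4%. Now take oak with 0.20 M of coupling partner, less than the substrate: at 40.0 h that partner is down to 0.257% of its charge, and L is 70.4%, far above 12.4%. That neighbour still holds 33.2% as substrate, and its side product stands on top at 37.2%.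

(All runs are simulated for an exercise.)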